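Everything rests on cutting the C1–O and C4–O bonds of the cyclohexane ring in one stroke. O1 and O4 are cis and 1,4 to each other and both trans to O5: the imprint of a peroxide bridge laid across C1 and C4 on the face opposite the C5 oxygen. In step 8 singlet oxygen adds to a ring-locked 3-silyloxy-1,3-diene that carries the ester at the C1 terminus and one stereocentre, a bulky silyl ether at C5; this creates the quaternary C1 carbinol and the C4 carbinol together and leaves C3 as a masked ketone, later reduced to axial O3. The endgame runs through the 1,5-lactone, acylated at O3 and then at O4.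

Key step: step 8

Remark: ring atoms are numbered as in quinic acid throughout (C1 carries the carboxyl; O1, O3, O4 on one face, O5 and the carboxyl on the other).
Assumption: the lipase of step 2 is taken to acetylate the hydroxyl that later becomes the C3 ketone; an enzyme of opposite preference would give the same monoacetate 3 by mono-hydrolysis of the meso diacetate.

Step 1
Reactants: 1 methyl 3,5-dihydroxybenzoate
Product: 2 methyl all-cis-3,5-dihydroxycyclohexane-1-carboxylate (meso)
Conditions: H2 (100 bar), 5% Rh/Al2O3, MeOH, AcOH (cat.), 80 °C; recrystallization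
Reagents that add atoms: none
Why: Heterogeneous arene hydrogenation on rhodium delivers all six hydrogens from the catalyst-bound face, so ester and both hydroxyls end up all-cis in a meso cyclohexane, and rhodium saturates phenols with little C–O hydrogenolysis.

Step 2
Reactants: 2 methyl all-cis-3,5-dihydroxycyclohexane-1-carboxylate
Product: 3 methyl (1S,3S,5R)-3-acetoxy-5-hydroxycyclohexane-1-carboxylate (all-cis)
Conditions: lipase from Burkholderia cepacia (immobilized), vinyl acetate, tert-butyl methyl ether, 30 °C
Reagents that add atoms: vinyl acetate, C=COC(C)=O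
Why: Lipase-catalysed irreversible transesterification (enzymatic desymmetrization of a meso diol) acylates one enantiotopic hydroxyl only, so the absolute configuration at C1, C3 and C5 is fixed here by enzyme control while vinyl alcohol leaves as acetaldehyde.

Step 3
Reactants: 3 methyl (1S,3S,5R)-3-acetoxy-5-hydroxycyclohexane-1-carboxylate
Product: 4 methyl (1R,3S,5R)-3-acetoxy-5-(triisopropylsilyloxy)cyclohexane-1-carboxylate (all-cis)
Conditions: TIPSOTf, 2,6-lutidine, CH2Cl2, 0 °C
Reagents that add atoms: triisopropylsilyl trifluoromethanesulfonate, CC(C)[Si](C(C)C)(C(C)C)OS(=O)(=O)C(F)(F)F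
Why: Silylation of a secondary alcohol with a silyl triflate and a hindered pyridine base; the triisopropylsilyl ether is chosen because it does not migrate to O3, survives enolates and dilute acid, and is bulky enough to shield one ring face in step 8.

Step 4
Reactants: 4 methyl (1R,3S,5R)-3-acetoxy-5-(triisopropylsilyloxy)cyclohexane-1-carboxylate
Product: 5 methyl (1R,3S,5R)-3-hydroxy-5-(triisopropylsilyloxy)cyclohexane-1-carboxylate (all-cis)
Conditions: K2CO3, MeOH, 0 °C → rt
Reagents that add atoms: none
Why: Base-catalysed methanolysis (transesterification) removes the acetate while the methyl ester exchanges degenerately, and the all-equatorial chair keeps the silyl group out of reach of O3 so that no enantiomer-scrambling silyl shift can occur.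

Step 5
Reactants: 5 methyl (1R,3S,5R)-3-hydroxy-5-(triisopropylsilyloxy)cyclohexane-1-carboxylate
Product: 7 methyl 1-chloro-3-hydroxy-5-(triisopropylsilyloxy)cyclohexane-1-carboxylate (C1 epimers; 3-OH and 5-OSi cis as in 5), via dilithium alkoxide-enolate 6 (not isolated)
Conditions: LiN(iPr)2 (2.3 equiv), THF, −78 °C; C2Cl6, −78 → −40 °C; NH4Cl (aq)
Reagents that add atoms: hexachloroethane, ClC(Cl)(Cl)C(Cl)(Cl)Cl
Why: Ester enolate halogenation: two equivalents of amide base give the O3 alkoxide and the only possible ester enolate, at C1, which takes a positive chlorine from hexachloroethane, so the future alkene terminus is marked without any regiochemical choice and the C1 configuration is irrelevant because this carbon becomes trigonal in step 6.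

Step 6
Reactants: 7 methyl 1-chloro-3-hydroxy-5-(triisopropylsilyloxy)cyclohexane-1-carboxylate
Product: 9 methyl (5R)-3-oxo-5-(triisopropylsilyloxy)cyclohex-1-ene-1-carboxylate, via beta-chloro ketone 8 (not isolated)
Conditions: Dess–Martin periodinane, CH2Cl2, 0 °C → rt; then Et3N, 0 °C, brief
Reagents that add atoms: none
Why: Dess–Martin oxidation followed by E1cB elimination: once C3 is a ketone only the C2 hydrogens are both acidic and next to the chloride-bearing carbon, so the amine can expel chloride only toward C1=C2 and the C5 stereocentre is untouched.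

Step 7
Reactants: 9 methyl (5R)-3-oxo-5-(triisopropylsilyloxy)cyclohex-1-ene-1-carboxylate
Product: 11 methyl (5R)-3-(tert-butyldimethylsilyloxy)-5-(triisopropylsilyloxy)cyclohexa-1,3-diene-1-carboxylate, via lithium dienolate 10 (not isolated)
Conditions: LiN(iPr)2 (1.05 equiv), THF, −78 °C; TBSOTf, −78 °C; Et3N; rapid filtration through Et3N-deactivated silica, used at once
Reagents that add atoms: tert-butyldimethylsilyl trifluoromethanesulfonate, CC(C)(C)[Si](C)(C)OS(=O)(=O)C(F)(F)F
Why: Kinetic alpha-prime deprotonation of a cyclohexenone by a lithium amide gives the cross-conjugated C3=C4 dienolate, which the silyl triflate traps on oxygen (silyl dienol ether formation), and at −78 °C beta-silyloxy lithium enolates of this kind should not expel the C5 oxygen.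

Step 8
Reactants: 11 methyl (5R)-3-(tert-butyldimethylsilyloxy)-5-(triisopropylsilyloxy)cyclohexa-1,3-diene-1-carboxylate; 12 dioxygen
Product: 13 methyl 5-(tert-butyldimethylsilyloxy)-8-(triisopropylsilyloxy)-2,3-dioxabicyclo[2.2.2]oct-5-ene-1-carboxylate (peroxide bridge from C1 to C4 of the quinate ring on the face opposite the C5 silyloxy group)
Conditions: O2, hν (visible), tetraphenylporphyrin (cat.), CH2Cl2, −78 °C
Reagents that add atoms: dioxygen, O=O
Why: Triplet-excited tetraphenylporphyrin passes its energy to O2, and the singlet oxygen formed adds suprafacially to the s-cis-locked diene C1=C2–C3=C4 in a concerted but asynchronous [4+2] cycloaddition that begins at the nucleophilic enol-ether carbon C4 and ends at C1. The closest known reaction type is endoperoxide formation from 2-silyloxycyclohexa-1,3-dienes and other homoannular dienes. The one new ring, the 1,2-dioxane of the 2,3-dioxabicyclo[2.2.2]octene, closes by cycloaddition with both C–O bonds formed on the same diene face. C1 and C4 are therefore set cis to each other by the suprafacial mode, and their sense is controlled by the C5 stereocentre, whose bulky triisopropylsilyloxy group next to C4 blocks one face so that oxygen enters anti to it. Two selectivities are needed: facial selectivity, secured by that C5 ether, and periselectivity over 1,4-silyl transfer and dioxetane formation at the enol ether, secured by the ring-locked cisoid diene, the bulky tert-butyldimethylsilyl group on the enol oxygen, the non-polar solvent and the low temperature. The ester at C1 should slow but not stop the closure, because the 3-silyloxy group raises the diene HOMO.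

Step 9
Reactants: 13 endoperoxide
Product: 15 methyl 5-O-(triisopropylsilyl)-3-dehydroquinate (1-OH and 4-OH cis; 5-OSi trans to both), via silyl enol ether diol 14 (not isolated)
Conditions: thiourea, MeOH (moist), 0 °C → rt; then 0.1 M HCl (aq), THF, 0 °C; used without storage
Reagents that add atoms: none
Why: Thiourea reduction of a dialkyl peroxide cleaves only the O–O bond, so C1 and C4 keep their configuration, and cold dilute acid then hydrolyses the silyl enol ether by protonation at C2 much faster than it attacks the alkyl silyl ether or dehydrates the beta-hydroxy ketone.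

Step 10
Reactants: 15 methyl 5-O-(triisopropylsilyl)-3-dehydroquinate
Product: 16 methyl 5-O-(triisopropylsilyl)quinate
Conditions: LiBH(sec-Bu)3 (3.5 equiv), THF, −78 °C; NH4Cl (aq)
Reagents that add atoms: none
Why: Diastereoselective ketone reduction with a bulky trialkylborohydride: in the chair with O4 and O5 equatorial the axial O1 blocks the axial trajectory, so hydride enters equatorially from the face opposite O1 and the new C3 hydroxyl is axial, cis to O4 and O1 (substrate control), while the hindered tertiary alpha-hydroxy ester is not reduced at −78 °C.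

Step 11
Reactants: 16 methyl 5-O-(triisopropylsilyl)quinate
Product: 18 (1S,3R,4R,5R)-1,3,4-trihydroxy-6-oxabicyclo[3.2.1]octan-7-one (quinic acid 1,5-lactone), via methyl quinate 17 (not isolated)
Conditions: HCl (1.25 M in MeOH), 40 °C; evaporate; TsOH·H2O (cat.), toluene–DMF, reflux (Dean–Stark)
Reagents that add atoms: none
Why: Acid methanolysis of the silyl ether frees O5, and acid-catalysed intramolecular transesterification (lactonization) then joins O5 to the cis C1 carboxyl through the diaxial chair as methanol distils off; no stereocentre is touched, and the lactone masks O5 and the acid while turning O3 equatorial and O4 axial.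

Step 12
Reactants: 19 caffeic acid
Product: 20 (E)-3-(3,4-diacetoxyphenyl)prop-2-enoic acid
Conditions: Ac2O, pyridine, DMAP (cat.), rt; aqueous work-up
Reagents that add atoms: acetic anhydride, CC(=O)OC(C)=O
Why: Acetylation of phenols with acetic anhydride and pyridine; the mixed anhydride formed at the carboxyl is hydrolysed on work-up, and the acetates keep the phenols out of the later acylations.

Step 13
Reactants: 18 quinic acid 1,5-lactone; 20 (E)-3-(3,4-diacetoxyphenyl)prop-2-enoic acid
Product: 22 3-O-(3,4-di-O-acetylcaffeoyl)quinic acid 1,5-lactone, via 3,4-di-O-acetylcaffeoyl chloride 21 (not isolated)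
Conditions: 20, (COCl)2, DMF (cat.), CH2Cl2, 0 °C → rt, evaporate; then 18, pyridine, −20 → 0 °C, slow addition of 21 (1.0 equiv)
Reagents that add atoms: none
Why: Acid chloride formation with oxalyl chloride and pyridine-mediated esterification: in the lactone the equatorial secondary O3 hydroxyl is far more accessible than the axial O4 hydroxyl or the tertiary O1 hydroxyl, so one equivalent of acid chloride at low temperature should acylate O3.

Step 14
Reactants: 23 p-coumaric acid
Product: 24 (E)-3-(4-acetoxyphenyl)prop-2-enoic acid
Conditions: Ac2O, pyridine, DMAP (cat.), rt; aqueous work-up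
Reagents that add atoms: acetic anhydride, CC(=O)OC(C)=O
Why: Phenol acetylation as in step 12, so that only the carboxyl of the coumaric unit is activated later.

Step 15
Reactants: 22 3-O-(3,4-di-O-acetylcaffeoyl)quinic acid 1,5-lactone; 24 (E)-3-(4-acetoxyphenyl)prop-2-enoic acid
Product: 26 3-O-(3,4-di-O-acetylcaffeoyl)-4-O-(4-O-acetyl-p-coumaroyl)quinic acid 1,5-lactone, via 4-O-acetyl-p-coumaroyl chloride 25 (not isolated)
Conditions: 24, (COCl)2, DMF (cat.), CH2Cl2, evaporate; then 22, pyridine, DMAP (cat.), CH2Cl2, 0 °C → rt
Reagents that add atoms: none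
Why: DMAP-catalysed acylation drives the acid chloride onto the one remaining secondary hydroxyl, the axial O4, while the tertiary O1 hydroxyl next to the lactone carbonyl reacts much more slowly, and the aprotic non-nucleophilic medium avoids O3 to O4 acyl migration.

Step 16
Reactants: 26 3-O-(3,4-di-O-acetylcaffeoyl)-4-O-(4-O-acetyl-p-coumaroyl)quinic acid 1,5-lactone
Product: 27 3-O-caffeoyl-4-O-p-coumaroylquinic acid (CNP0077575.1)
Conditions: 1 M HCl (aq), THF, rt, prolonged stirring
Reagents that add atoms: water, O
Why: Acid-catalysed hydrolysis opens the strained bicyclic lactone to the hydroxy acid and cleaves the three aryl acetates, which are much more labile than the two alkyl cinnamate esters, and acyl migration to the freed O5, a base-promoted process, is held back at low pH; no stereocentre is affected.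

Compound list
1 | methyl 3,5-dihydroxybenzoate | COC(=O)c1cc(O)cc(O)c1 | starting material
2 | methyl all-cis-3,5-dihydroxycyclohexane-1-carboxylate (meso; ester and both hydroxyls on one face) | COC(=O)[C@@H]1C[C@H](O)C[C@H](O)C1 | intermediate
3 | methyl (1S,3S,5R)-3-acetoxy-5-hydroxycyclohexane-1-carboxylate (all-cis) | COC(=O)[C@@H]1C[C@H](OC(C)=O)C[C@H](O)C1 | intermediate
4 | methyl (1R,3S,5R)-3-acetoxy-5-(triisopropylsilyloxy)cyclohexane-1-carboxylate (all-cis) | COC(=O)[C@@H]1C[C@H](OC(C)=O)C[C@H](O[Si](C(C)C)(C(C)C)C(C)C)C1 | intermediate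
5 | methyl (1R,3S,5R)-3-hydroxy-5-(triisopropylsilyloxy)cyclohexane-1-carboxylate (all-cis) | COC(=O)[C@@H]1C[C@H](O)C[C@H](O[Si](C(C)C)(C(C)C)C(C)C)C1 | intermediate
6 | dilithium alkoxide-enolate of 5 (lithium O3 alkoxide, lithium ester enolate at C1; not isolated) | [Li]OC(OC)=C1C[C@H](O[Li])C[C@H](O[Si](C(C)C)(C(C)C)C(C)C)C1 | intermediate
7 | methyl 1-chloro-3-hydroxy-5-(triisopropylsilyloxy)cyclohexane-1-carboxylate (3-OH and 5-OSi cis as in 5; C1 epimers, C1 left undefined) | COC(=O)C1(Cl)C[C@H](O)C[C@H](O[Si](C(C)C)(C(C)C)C(C)C)C1 | intermediate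
8 | methyl 1-chloro-3-oxo-5-(triisopropylsilyloxy)cyclohexane-1-carboxylate (C5 as in 5; C1 epimers; not isolated) | COC(=O)C1(Cl)CC(=O)C[C@H](O[Si](C(C)C)(C(C)C)C(C)C)C1 | intermediate
9 | methyl (5R)-3-oxo-5-(triisopropylsilyloxy)cyclohex-1-ene-1-carboxylate | COC(=O)C1=CC(=O)C[C@H](O[Si](C(C)C)(C(C)C)C(C)C)C1 | intermediate
10 | lithium (5R)-dienolate of 9 (C1=C2 and C3=C4, O–Li on C3; not isolated) | COC(=O)C1=CC(O[Li])=C[C@H](O[Si](C(C)C)(C(C)C)C(C)C)C1 | intermediate
11 | methyl (5R)-3-(tert-butyldimethylsilyloxy)-5-(triisopropylsilyloxy)cyclohexa-1,3-diene-1-carboxylate | COC(=O)C1=CC(O[Si](C)(C)C(C)(C)C)=C[C@H](O[Si](C(C)C)(C(C)C)C(C)C)C1 | intermediate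
12 | dioxygen | O=O | starting material
13 | methyl 5-(tert-butyldimethylsilyloxy)-8-(triisopropylsilyloxy)-2,3-dioxabicyclo[2.2.2]oct-5-ene-1-carboxylate (peroxide bridge anti to the 8-silyloxy group) | O1[C@H]2[C@H](O[Si](C(C)C)(C(C)C)C(C)C)C[C@](O1)(C(=O)OC)C=C2O[Si](C)(C)C(C)(C)C | intermediate
14 | methyl 1,4-dihydroxy-3-(tert-butyldimethylsilyloxy)-5-(triisopropylsilyloxy)cyclohex-2-ene-1-carboxylate (1-OH and 4-OH cis; 5-OSi trans to both; not isolated) | COC(=O)[C@]1(O)C=C(O[Si](C)(C)C(C)(C)C)[C@@H](O)[C@H](O[Si](C(C)C)(C(C)C)C(C)C)C1 | intermediate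
15 | methyl 5-O-(triisopropylsilyl)-3-dehydroquinate (methyl 1,4-dihydroxy-3-oxo-5-silyloxycyclohexane-1-carboxylate; 1-OH and 4-OH cis; 5-OSi trans to both) | COC(=O)[C@]1(O)CC(=O)[C@@H](O)[C@H](O[Si](C(C)C)(C(C)C)C(C)C)C1 | intermediate
16 | methyl 5-O-(triisopropylsilyl)quinate (1-OH, 3-OH and 4-OH cis; 5-OSi trans) | COC(=O)[C@]1(O)C[C@@H](O)[C@@H](O)[C@H](O[Si](C(C)C)(C(C)C)C(C)C)C1 | intermediate
17 | methyl quinate, methyl (1S,3R,4S,5R)-1,3,4,5-tetrahydroxycyclohexane-1-carboxylate (not isolated) | COC(=O)[C@]1(O)C[C@@H](O)[C@@H](O)[C@H](O)C1 | intermediate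
18 | quinic acid 1,5-lactone, (1S,3R,4R,5R)-1,3,4-trihydroxy-6-oxabicyclo[3.2.1]octan-7-one | O[C@@]12C[C@@H](O)[C@@H](O)[C@@H](C1)OC2=O | intermediate
19 | caffeic acid | O=C(O)/C=C/c1ccc(O)c(O)c1 | starting material
20 | (E)-3-(3,4-diacetoxyphenyl)prop-2-enoic acid | CC(=O)Oc1ccc(/C=C/C(=O)O)cc1OC(C)=O | intermediate
21 | (E)-3-(3,4-diacetoxyphenyl)prop-2-enoyl chloride (not isolated) | CC(=O)Oc1ccc(/C=C/C(Cl)=O)cc1OC(C)=O | intermediate
22 | 3-O-(3,4-di-O-acetylcaffeoyl)quinic acid 1,5-lactone (ester on the equatorial O3; O1 and O4 free) | O[C@@]12C[C@@H](OC(=O)/C=C/c3ccc(OC(C)=O)c(OC(C)=O)c3)[C@@H](O)[C@@H](C1)OC2=O | intermediate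
23 | p-coumaric acid | O=C(O)/C=C/c1ccc(O)cc1 | starting material
24 | (E)-3-(4-acetoxyphenyl)prop-2-enoic acid | CC(=O)Oc1ccc(/C=C/C(=O)O)cc1 | intermediate
25 | (E)-3-(4-acetoxyphenyl)prop-2-enoyl chloride (not isolated) | CC(=O)Oc1ccc(/C=C/C(Cl)=O)cc1 | intermediate
26 | 3-O-(3,4-di-O-acetylcaffeoyl)-4-O-(4-O-acetyl-p-coumaroyl)quinic acid 1,5-lactone (O1 free) | O[C@@]12C[C@@H](OC(=O)/C=C/c3ccc(OC(C)=O)c(OC(C)=O)c3)[C@@H](OC(=O)/C=C/c3ccc(OC(C)=O)cc3)[C@@H](C1)OC2=O | intermediate
27 | 3-O-caffeoyl-4-O-p-coumaroylquinic acid (O1, O3, O4 on one face; O5 and carboxyl on the other; both alkenes E) | O=C(/C=C/c1ccc(O)cc1)O[C@H]1[C@H](O)C[C@](O)(C(=O)O)C[C@H]1OC(=O)/C=C/c1ccc(O)c(O)c1 | target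

Total step count: 16. Longest linear sequence: 14 steps (steps 1 to 11, then 13, 15 and 16); steps 12 and 14 prepare the two acyl components.

Steps most likely to fail

Step 8. The small dienophile may discriminate poorly between the two diene faces, or the polarized transition state may collapse by 1,4-silyl transfer to a 4-silylperoxy enone or by dioxetane formation and C3–C4 cleavage instead of closing at the ester-bearing C1. The fallback installs the two oxygens one after the other and sets out from diene 11. Rubottom oxidation (dimethyldioxirane, acetone–CH2Cl2, −78 °C, then mild acid) epoxidizes the electron-rich C3=C4 enol ether anti to the C5 silyloxy group and should give methyl 5-O-(triisopropylsilyl)-3-dehydroshikimate F1. Weitz–Scheffer epoxidation of its electron-poor C1=C2 bond (t-BuOOH, benzyltrimethylammonium hydroxide cat., THF, −20 °C), again anti to the C5 ether, should give the 1,2-epoxy ketone F2. Reductive opening of the C2–O bond with Na[PhSeB(OEt)3] (from (PhSe)2 and NaBH4, EtOH, AcOH) then leaves the C1 carbinol, and the sequence rejoins the route at 15.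

Step 5. Chlorine transfer to the hindered tertiary enolate may be sluggish, or the neighbouring alkoxide may set off lactonization or self-condensation. The fallback drops the C1 marker and dehydrogenates the ketone instead, setting out from alcohol 5. Dess–Martin oxidation should give methyl cis-3-oxo-5-(triisopropylsilyloxy)cyclohexane-1-carboxylate F3. Kinetic enolization with LiN(iPr)2 and Me3SiCl (THF, −78 °C), steered toward C2 by the bulky ether on C5, should give the trimethylsilyl enol ether F4. Saegusa–Ito oxidation with Pd(OAc)2 (MeCN, rt) then rejoins the route at enone 9. The regiochemistry of the enolization is the point to check in this variant.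

Step 13. The rate difference between the equatorial O3 and the axial O4 hydroxyl may be too small, so that mono- and diesters form side by side. The fallback replaces intrinsic reactivity by tin activation and sets out from lactone 18. Bu2SnO (MeOH, reflux, then evaporation) should bridge the cis O3/O4 diol as the 3,4-O-dibutylstannylene acetal F5. Acid chloride 21 (CH2Cl2, 0 °C) then acylates the equatorial tin-bound O3, as is usual for stannylene acetals of cis diols, and aqueous work-up rejoins the route at 22.

Further compounds
F1 | step 8 | methyl (4S,5R)-4-hydroxy-3-oxo-5-(triisopropylsilyloxy)cyclohex-1-ene-1-carboxylate (methyl 5-O-triisopropylsilyl-3-dehydroshikimate) | COC(=O)C1=CC(=O)[C@@H](O)[C@H](O[Si](C(C)C)(C(C)C)C(C)C)C1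
F2 | step 8 | methyl 1,2-epoxy-4-hydroxy-3-oxo-5-(triisopropylsilyloxy)cyclohexane-1-carboxylate (epoxide oxygen cis to 4-OH and trans to 5-OSi) | COC(=O)[C@]12O[C@H]1C(=O)[C@@H](O)[C@H](O[Si](C(C)C)(C(C)C)C(C)C)C2
F3 | step 5 | methyl cis-3-oxo-5-(triisopropylsilyloxy)cyclohexane-1-carboxylate (C1 and C5 as in 5) | COC(=O)[C@@H]1CC(=O)C[C@H](O[Si](C(C)C)(C(C)C)C(C)C)C1
F4 | step 5 | methyl cis-3-(trimethylsilyloxy)-5-(triisopropylsilyloxy)cyclohex-2-ene-1-carboxylate | COC(=O)[C@@H]1C=C(O[Si](C)(C)C)C[C@H](O[Si](C(C)C)(C(C)C)C(C)C)C1
F5 | step 13 | 3,4-O-dibutylstannylene acetal of quinic acid 1,5-lactone | O[C@@]12C[C@@H](O[Sn]3(CCCC)CCCC)[C@@H](O3)[C@@H](C1)OC2=O
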